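**Retrosynthetic overview**

- The angelate is put on last, onto the free C3 hydroxyl. Before that, the C4–C5 bond closes the seven-membered ring by a SmI2 Reformatsky aldol, and in the same flask an Evans–Tishchenko hydride shift from a chiral epoxy aldehyde installs the C5 epoxy ester and the C3 alcohol (1,3-anti).
- Enabling feature: C2 and C7, the two one-carbon bridges of the bicyclo[3.1.1]heptenone, carry their arms on the same face of the cyclobutane (1,3-diaxial), so C4 and C5 are held at bonding distance. Both arms hang on quaternary carbons (C2, C6), so enolate and aldehyde are unambiguous. The anti-1,3-diol with two different esters is exactly what aldol plus Tishchenko delivers.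
- Bicyclic core: an intramolecular vinylketene–alkene [2+2] cycloaddition builds the cyclobutane and the six-membered ring in one step from an acyclic dienynoic acid. Its single carbinol centre (later the C9 ketone) fixes the absolute configuration; it comes from a catalytic asymmetric vinylogous Mukaiyama aldol.
- Ring order: cyclobutane and six-membered ring (step 6), then the C7 side chain through a nitrile, then the enone, then the bromoketone from the alkyne, then the seven-membered ring (step 17).

Key step: step 17

Remark: atoms are located with the locants of tricyclo[5.4.0.0^2,8]undecane (C1, C2, C7, C8 = cyclobutane; C9 = ketone; C10=C11 = alkene), also in the intermediates. The unsaturated ester is read as the angelate (Z) and the epoxy ester as 2S,3R (methyl groups cis). The bisphosphoramide of step 3 is taken as the enantiomer that directs attack to the Si face of the aldehyde.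

**Route**

Step 1
Reactants: 1 (2E)-3-methylpent-2-en-4-yn-1-ol
Product: 2 (2E)-3-methylpent-2-en-4-ynal
Conditions: MnO2, CH2Cl2, rt; used as a solution
Reagents that add atoms: none
Why: Allylic oxidation with MnO2 should stop at the aldehyde and leave the E-enyne unchanged.

Step 2
Reactants: 3 methyl 3-methylbut-2-enoate
Product: 5 tert-butyl[(1-methoxy-3-methylbuta-1,3-dien-1-yl)oxy]dimethylsilane, via lithium dienolate 4 (not isolated)
Conditions: LiN(i-Pr)2 (LDA), THF, −78 °C; TBSCl, DMPU, −78 °C to rt
Reagents that add atoms: tert-butyldimethylsilyl chloride (CC(C)(C)[Si](C)(C)Cl)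
Why: γ-Deprotonation gives the extended enolate, which is silylated on oxygen (silyl ketene acetal formation).

Step 3
Reactants: 2 (2E)-3-methylpent-2-en-4-ynal; 5 silyl dienol ether
Product: 6 methyl (2E,5S,6E)-5-hydroxy-3,7-dimethylnona-2,6-dien-8-ynoate
Conditions: SiCl4 (1.1 equiv), chiral binaphthyl-2,2'-diamine-derived bisphosphoramide (5 mol %), i-Pr2NEt (10 mol %), CH2Cl2, −78 °C; aq. NaHCO3
Reagents that add atoms: none
Why: Vinylogous Mukaiyama aldol with Lewis-base-activated SiCl4, in which the dienol ether attacks through its γ-carbon the Si face of the conjugated aldehyde held on the chiral silicon cation; this sets the 5S carbinol (later C9), and γ-attack gives the 2E enoate.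

Step 4
Reactants: 6 hydroxy ester
Product: 7 methyl (2E,5S,6E)-5-{[tert-butyl(dimethyl)silyl]oxy}-3,7-dimethylnona-2,6-dien-8-ynoate
Conditions: TBSCl, imidazole, DMF, rt
Reagents that add atoms: tert-butyldimethylsilyl chloride (CC(C)(C)[Si](C)(C)Cl)
Why: Standard silylation of a secondary allylic alcohol, needed because a free hydroxyl would capture the ketene of step 6.

Step 5
Reactants: 7 silyl ether ester
Product: 8 (2E,5S,6E)-5-{[tert-butyl(dimethyl)silyl]oxy}-3,7-dimethylnona-2,6-dien-8-ynoic acid
Conditions: LiOH·H2O, THF/MeOH/H2O, rt; 1 M HCl to pH 4, 0 °C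
Reagents that add atoms: lithium hydroxide ([Li+].[OH-])
Why: Saponification of the methyl ester; hydroxide does not form the ester dienolate, so the δ-silyloxy group is not eliminated.

Step 6
Reactants: 8 dienynoic acid
Product: 11 (1R,2S,5R,7R)-2-{[tert-butyl(dimethyl)silyl]oxy}-7-ethynyl-7-methyl-4-methylidenebicyclo[3.1.1]heptan-6-one, via acid chloride 9 (not isolated), via vinylketene 10 (not isolated)
Conditions: 1-chloro-N,N,2-trimethylprop-1-en-1-amine, CH2Cl2, 0 °C to rt; then slow addition to Et3N, toluene, reflux, high dilution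
Reagents that add atoms: none
Why: γ-Dehydrochlorination gives the vinylketene, which undergoes the intramolecular ketene–alkene [2+2] cycloaddition in the crossed sense (ketene carbonyl carbon, later C7, to the alkene CH, later C8; ketene α-carbon, later C1, to the fully substituted alkene carbon, later C2); addition is suprafacial on the alkene, so the E-ethynyl group ends on the side of the carbonyl bridge, and allylic 1,3-strain between the silyloxy group and the Z-methyl group selects the face, so the one carbinol centre sets C1, C2 and C8.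

Step 7
Reactants: 11 cyclobutanone
Product: 12 2-[2-{[tert-butyl(dimethyl)silyl]oxy}-7-ethynyl-7-methyl-4-methylidenebicyclo[3.1.1]heptan-6-ylidene]propanenitrile (ring stereocentres as in 11; E/Z mixture)
Conditions: diethyl (1-cyanoethyl)phosphonate, NaH, THF, 0 °C; then 11, 0 to 60 °C
Reagents that add atoms: diethyl (1-cyanoethyl)phosphonate (CCOP(=O)(OCC)C(C)C#N)
Why: Horner–Wadsworth–Emmons olefination, in which the strained carbonyl and the slim cyanophosphonate anion should offset the shielding; no stereocentre is formed and both alkene isomers converge in step 9.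

Step 8
Reactants: 12 silyl ether
Product: 13 2-[7-ethynyl-2-hydroxy-7-methyl-4-methylidenebicyclo[3.1.1]heptan-6-ylidene]propanenitrile (ring stereocentres as in 11; E/Z mixture)
Conditions: HF·pyridine, THF, 0 °C to rt
Reagents that add atoms: none
Why: Fluoride cleavage of the silyl ether frees the hydroxyl that serves as internal proton source in step 9.

Step 9
Reactants: 13 unsaturated nitrile
Product: 14 2-[7-ethynyl-2-hydroxy-7-methyl-4-methylidenebicyclo[3.1.1]heptan-6-yl]propanenitrile (side chain on C6 syn to the ethynyl group; both epimers at the nitrile carbon)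
Conditions: Mg turnings, MeOH, 0 °C to rt
Reagents that add atoms: none
Why: Dissolving-metal conjugate reduction of an α,β-unsaturated nitrile, in which the β-carbon (later C7) is protonated from the face of the three-carbon bridge, because the other face is covered by the ethynyl group on the neighbouring bridge and the 1,3-diaxial hydroxyl delivers the proton; the isolated alkene and alkyne are not reduced.

Step 10
Reactants: 14 nitrile
Product: 16 2-[7-ethynyl-2-hydroxy-7-methyl-4-methylidenebicyclo[3.1.1]heptan-6-yl]-2-methylpropanenitrile, via trilithio species 15 (not isolated)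
Conditions: LiN(i-Pr)2 (LDA, 3.3 equiv), THF, −78 °C; MeI (1.05 equiv), −78 to −40 °C; H2O
Reagents that add atoms: iodomethane (CI)
Why: α-Alkylation of the nitrile-stabilised carbanion creates the quaternary C6 and removes the epimeric centre; the lithium alkoxide and acetylide should not be methylated at this temperature without a polar additive.

Step 11
Reactants: 16 tertiary nitrile
Product: 18 2-[7-ethynyl-2-hydroxy-7-methyl-4-methylidenebicyclo[3.1.1]heptan-6-yl]-2-methylpropanal, via N-aluminio imine 17 (not isolated)
Conditions: i-Bu2AlH (3 equiv), toluene, −78 to 0 °C; aq. KNaC4H4O6, then 1 M HCl/THF, 0 °C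
Reagents that add atoms: water (O)
Why: Partial reduction of a nitrile by i-Bu2AlH stops at the aluminium imine, which is hydrolysed to the non-enolisable neopentyl aldehyde (C5).

Step 12
Reactants: 18 hydroxy aldehyde
Product: 20 2-[(1R,5R,6R,7S)-6-ethynyl-4,6-dimethyl-2-oxobicyclo[3.1.1]hept-3-en-7-yl]-2-methylpropanal, via deconjugated enone 19 (not isolated)
Conditions: Dess–Martin periodinane, NaHCO3, CH2Cl2, 0 °C to rt; filter; DBU (0.2 equiv), CH2Cl2, rt
Reagents that add atoms: none
Why: Dess–Martin oxidation gives the β,γ-unsaturated ketone and DBU moves the exocyclic alkene into conjugation through the dienolate; the aldehyde has no α-hydrogen and the alkyne is inert.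

Step 13
Reactants: 20 terminal alkyne
Product: 21 2-[(1R,5R,6R,7S)-6-(bromoethynyl)-4,6-dimethyl-2-oxobicyclo[3.1.1]hept-3-en-7-yl]-2-methylpropanal
Conditions: N-bromosuccinimide, AgNO3 (10 mol %), acetone, rt, dark
Reagents that add atoms: N-bromosuccinimide (BrN1C(=O)CCC1=O)
Why: Silver-catalysed electrophilic bromination of a terminal alkyne through the silver acetylide, neutral and selective beside the enone and aldehyde.

Step 14
Reactants: 21 bromoalkyne
Product: 22 2-[(1R,5R,6R,7S)-6-(bromoacetyl)-4,6-dimethyl-2-oxobicyclo[3.1.1]hept-3-en-7-yl]-2-methylpropanal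
Conditions: (XPhos)AuNTf2 (3 mol %), H2O (3 equiv), 1,2-dichloroethane, 40 °C
Reagents that add atoms: water (O)
Why: Gold-catalysed hydration of a 1-bromoalkyne places oxygen on the carbon remote from bromine and gives the α-bromomethyl ketone under neutral conditions.

Step 15
Reactants: 23 (2E)-2-methylbut-2-en-1-ol
Product: 24 [(2R,3R)-2,3-dimethyloxiran-2-yl]methanol
Conditions: Ti(Oi-Pr)4 (10 mol %), D-(−)-diethyl tartrate (12 mol %), t-BuOOH, 4 Å molecular sieves, CH2Cl2, −20 °C
Reagents that add atoms: tert-butyl hydroperoxide (CC(C)(C)OO)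
Why: Sharpless asymmetric epoxidation, in which the D-(−)-tartrate should give the 2R,3R epoxide (mirror image of the 2S,3S outcome of L-(+)-tartrate with E-allylic alcohols) and the E-alkene fixes the cis methyl groups.

Step 16
Reactants: 24 epoxy alcohol
Product: 25 (2S,3R)-2,3-dimethyloxirane-2-carbaldehyde
Conditions: Dess–Martin periodinane, NaHCO3, CH2Cl2, 0 °C to rt; bulb-to-bulb distillation
Reagents that add atoms: none
Why: Dess–Martin oxidation of a primary alcohol; the α-carbon is quaternary, so the aldehyde can neither epimerise nor enolise.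

Step 17
Reactants: 22 bromoketone aldehyde; 25 epoxy aldehyde
Product: 29 (1R,2R,3R,5R,7S,8R)-3-hydroxy-2,6,6,11-tetramethyl-9-oxotricyclo[5.4.0.0^2,8]undec-10-en-5-yl (2S,3R)-2,3-dimethyloxirane-2-carboxylate, via samarium enolate 26 (not isolated), via samarium aldolate 27 (not isolated), via samarium hemiacetalate 28 (not isolated)
Conditions: SmI2 (2.05 equiv, 0.1 M in THF), THF, −78 °C; then 25 (4 equiv), −78 to −10 °C; aq. NaHCO3
Reagents that add atoms: none
Why: Proposed new method: SmI2 reduces the C–Br bond of 22 to the samarium enolate 26, which closes the cycloheptane ring by aldol addition of C4 to the neopentyl aldehyde carbon C5 (intramolecular samarium Reformatsky reaction, 7-(enolexo)-exo-trig) to give aldolate 27; its samarium-bound oxygen then adds to aldehyde 25 (hemiacetalate 28) and the hemiacetal hydrogen shifts to the C3 ketone through a six-membered samarium-bridged transition state (Evans–Tishchenko step), which leaves the epoxy acid as the C5 ester and C3 as the free alcohol. The closest known reaction types are the SmI2 Reformatsky closure of medium rings, the samarium-catalysed aldol–Tishchenko reaction of a ketone with two equivalents of one aldehyde and the Evans–Tishchenko reduction of isolated β-hydroxy ketones; new is their union in one flask in a ring-closing sense with a second, chiral aldehyde as hydride donor. C3 is set by the internal hydride delivery from the face of the C5 oxygen (1,3-anti, the rule of this reduction). C5 cannot be set by the core, because the new ring lies in a local mirror plane of the bicyclo[4.1.1]octane part and the enone bridge that breaks this symmetry sits on the far side of the cyclobutane; it is left to aldehyde 25 under Curtin–Hammett conditions, the aldol step being reversible on trivalent samarium and the hydride shift product-determining, and with samarium chelated by the hemiacetal and epoxide oxygens only the aldolate with the C5–O bond on the C1 side should place the epoxide ring carbon beside the small migrating hydrogen and not against the C5–O flank next to the C6 methyl groups. The step needs electron transfer to the bromoketone before the enone or the aldehyde (the α-bromoketone is by far the best acceptor at −78 °C), one defined enolate (the bromide marks it, and C2 and C6 are quaternary, so neither arm nor 25 can enolise elsewhere), ring closure over intermolecular aldol (the two arms stand syn and 1,3-diaxial on C2 and C7 of the cyclobutane) and no acyl migration (the ester is α-quaternary and hindered).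

Step 18
Reactants: 29 hydroxy epoxy ester
Product: 30 (1R,2R,3R,5R,7S,8R)-2,6,6,11-tetramethyl-3-{[(2Z)-2-methylbut-2-enoyl]oxy}-9-oxotricyclo[5.4.0.0^2,8]undec-10-en-5-yl (2S,3R)-2,3-dimethyloxirane-2-carboxylate
Conditions: angelic acid, 2,4,6-trichlorobenzoyl chloride, Et3N, toluene, rt; then 29, 75 °C, no DMAP
Reagents that add atoms: angelic acid (C/C=C(/C)C(=O)O)
Why: Yamaguchi-type esterification through the mixed anhydride without a nucleophilic catalyst, conditions under which the Z-acid should not isomerise to the tiglate; the C3 hydroxyl is the only free one.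

**Compound list**

1 | (2E)-3-methylpent-2-en-4-yn-1-ol | OC/C=C(\C)C#C | starting material
2 | (2E)-3-methylpent-2-en-4-ynal | O=C/C=C(\C)C#C | intermediate
3 | methyl 3-methylbut-2-enoate | COC(=O)C=C(C)C | starting material
4 | lithium 1-methoxy-3-methylbuta-1,3-dien-1-olate | COC(O[Li])=CC(C)=C | intermediate
5 | tert-butyl[(1-methoxy-3-methylbuta-1,3-dien-1-yl)oxy]dimethylsilane | COC(O[Si](C)(C)C(C)(C)C)=CC(C)=C | intermediate
6 | methyl (2E,5S,6E)-5-hydroxy-3,7-dimethylnona-2,6-dien-8-ynoate | COC(=O)/C=C(\C)C[C@H](O)/C=C(\C)C#C | intermediate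
7 | methyl (2E,5S,6E)-5-{[tert-butyl(dimethyl)silyl]oxy}-3,7-dimethylnona-2,6-dien-8-ynoate | COC(=O)/C=C(\C)C[C@H](O[Si](C)(C)C(C)(C)C)/C=C(\C)C#C | intermediate
8 | (2E,5S,6E)-5-{[tert-butyl(dimethyl)silyl]oxy}-3,7-dimethylnona-2,6-dien-8-ynoic acid | OC(=O)/C=C(\C)C[C@H](O[Si](C)(C)C(C)(C)C)/C=C(\C)C#C | intermediate
9 | (2E,5S,6E)-5-{[tert-butyl(dimethyl)silyl]oxy}-3,7-dimethylnona-2,6-dien-8-ynoyl chloride | ClC(=O)/C=C(\C)C[C@H](O[Si](C)(C)C(C)(C)C)/C=C(\C)C#C | intermediate
10 | (5S,6E)-5-{[tert-butyl(dimethyl)silyl]oxy}-7-methyl-3-methylidenenona-1,6-dien-8-yn-1-one (vinylketene) | O=C=CC(=C)C[C@H](O[Si](C)(C)C(C)(C)C)/C=C(\C)C#C | intermediate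
11 | (1R,2S,5R,7R)-2-{[tert-butyl(dimethyl)silyl]oxy}-7-ethynyl-7-methyl-4-methylidenebicyclo[3.1.1]heptan-6-one (ethynyl and silyloxy both on the side of the carbonyl bridge) | C#C[C@@]1(C)[C@H]2C(=O)[C@@H]1C(=C)C[C@@H]2O[Si](C)(C)C(C)(C)C | intermediate
12 | 2-[2-{[tert-butyl(dimethyl)silyl]oxy}-7-ethynyl-7-methyl-4-methylidenebicyclo[3.1.1]heptan-6-ylidene]propanenitrile (ring as in 11; E/Z mixture) | C#C[C@@]1(C)[C@H]2C(=C(C)C#N)[C@@H]1C(=C)C[C@@H]2O[Si](C)(C)C(C)(C)C | intermediate
13 | 2-[7-ethynyl-2-hydroxy-7-methyl-4-methylidenebicyclo[3.1.1]heptan-6-ylidene]propanenitrile (ring as in 11; E/Z mixture) | C#C[C@@]1(C)[C@H]2C(=C(C)C#N)[C@@H]1C(=C)C[C@@H]2O | intermediate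
14 | 2-[7-ethynyl-2-hydroxy-7-methyl-4-methylidenebicyclo[3.1.1]heptan-6-yl]propanenitrile (side chain syn to ethynyl; epimers at the nitrile carbon) | C#C[C@@]1(C)[C@H]2[C@@H](C(C)C#N)[C@@H]1C(=C)C[C@@H]2O | intermediate
15 | trilithio derivative of 14 (alkoxide, acetylide, nitrile α-carbanion) | [Li]C#C[C@@]1(C)[C@H]2[C@@H](C(C)([Li])C#N)[C@@H]1C(=C)C[C@@H]2O[Li] | intermediate
16 | 2-[7-ethynyl-2-hydroxy-7-methyl-4-methylidenebicyclo[3.1.1]heptan-6-yl]-2-methylpropanenitrile (stereocentres as in 14) | C#C[C@@]1(C)[C@H]2[C@@H](C(C)(C)C#N)[C@@H]1C(=C)C[C@@H]2O | intermediate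
17 | N-(diisobutylaluminio) imine of 18, as its O-diisobutylaluminium alkoxide | C#C[C@@]1(C)[C@H]2[C@@H](C(C)(C)C=N[Al](CC(C)C)CC(C)C)[C@@H]1C(=C)C[C@@H]2O[Al](CC(C)C)CC(C)C | intermediate
18 | 2-[7-ethynyl-2-hydroxy-7-methyl-4-methylidenebicyclo[3.1.1]heptan-6-yl]-2-methylpropanal (stereocentres as in 14) | C#C[C@@]1(C)[C@H]2[C@@H](C(C)(C)C=O)[C@@H]1C(=C)C[C@@H]2O | intermediate
19 | 2-[6-ethynyl-6-methyl-4-methylidene-2-oxobicyclo[3.1.1]heptan-7-yl]-2-methylpropanal (stereocentres as in 20) | C#C[C@@]1(C)[C@H]2[C@@H](C(C)(C)C=O)[C@@H]1C(=C)CC2=O | intermediate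
20 | 2-[(1R,5R,6R,7S)-6-ethynyl-4,6-dimethyl-2-oxobicyclo[3.1.1]hept-3-en-7-yl]-2-methylpropanal | C#C[C@@]1(C)[C@H]2[C@@H](C(C)(C)C=O)[C@@H]1C(C)=CC2=O | intermediate
21 | 2-[(1R,5R,6R,7S)-6-(bromoethynyl)-4,6-dimethyl-2-oxobicyclo[3.1.1]hept-3-en-7-yl]-2-methylpropanal | BrC#C[C@@]1(C)[C@H]2[C@@H](C(C)(C)C=O)[C@@H]1C(C)=CC2=O | intermediate
22 | 2-[(1R,5R,6R,7S)-6-(bromoacetyl)-4,6-dimethyl-2-oxobicyclo[3.1.1]hept-3-en-7-yl]-2-methylpropanal | BrCC(=O)[C@@]1(C)[C@H]2[C@@H](C(C)(C)C=O)[C@@H]1C(C)=CC2=O | intermediate
23 | (2E)-2-methylbut-2-en-1-ol | C/C=C(\C)CO | starting material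
24 | [(2R,3R)-2,3-dimethyloxiran-2-yl]methanol | OC[C@@]1(C)O[C@@H]1C | intermediate
25 | (2S,3R)-2,3-dimethyloxirane-2-carbaldehyde | O=C[C@@]1(C)O[C@@H]1C | intermediate
26 | diiodosamarium enolate of 22 | C=C(O[Sm](I)I)[C@@]1(C)[C@H]2[C@@H](C(C)(C)C=O)[C@@H]1C(C)=CC2=O | intermediate
27 | diiodosamarium (5R)-alkoxide of 5-hydroxy-2,6,6,11-tetramethyltricyclo[5.4.0.0^2,8]undec-10-ene-3,9-dione | O=C1C[C@@H](O[Sm](I)I)C(C)(C)[C@@H]2[C@H]3C(=O)C=C(C)[C@@H]2[C@]31C | intermediate
28 | diiodosamarium hemiacetalate of 27 with 25 | O=C1C[C@@H](OC(O[Sm](I)I)[C@@]2(C)O[C@@H]2C)C(C)(C)[C@@H]2[C@H]3C(=O)C=C(C)[C@@H]2[C@]31C | intermediate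
29 | (1R,2R,3R,5R,7S,8R)-3-hydroxy-2,6,6,11-tetramethyl-9-oxotricyclo[5.4.0.0^2,8]undec-10-en-5-yl (2S,3R)-2,3-dimethyloxirane-2-carboxylate | O[C@@H]1C[C@@H](OC(=O)[C@@]2(C)O[C@@H]2C)C(C)(C)[C@@H]2[C@H]3C(=O)C=C(C)[C@@H]2[C@]31C | intermediate
30 | (1R,2R,3R,5R,7S,8R)-2,6,6,11-tetramethyl-3-{[(2Z)-2-methylbut-2-enoyl]oxy}-9-oxotricyclo[5.4.0.0^2,8]undec-10-en-5-yl (2S,3R)-2,3-dimethyloxirane-2-carboxylate (CNP0149458.1) | C/C=C(/C)C(=O)O[C@@H]1C[C@@H](OC(=O)[C@@]2(C)O[C@@H]2C)C(C)(C)[C@@H]2[C@H]3C(=O)C=C(C)[C@@H]2[C@]31C | target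

**Step count and risks**

Total step count: 18. Longest linear sequence: 15 steps (1, 3 to 14, 17, 18).

Steps most likely to fail:

1. Step 17 (Proposed new method). The two aldolates are equally populated and differ only in which hydride-shift transition state the chiral aldehyde prefers. The discrimination may be too small, the retro-aldol may be too slow to feed the faster channel, or iodide on samarium may open the epoxide during the long second stage. The fallback uses known chemistry and sets out from 22. SmI2 (2.05 equiv, THF, −78 °C, cold acidic quench) performs only the intramolecular Reformatsky closure and should give the two β-hydroxy ketones, (1R,2R,5R,7S,8R)-5-hydroxy-2,6,6,11-tetramethyltricyclo[5.4.0.0^2,8]undec-10-ene-3,9-dione F1 and its 5S epimer F2. These are separated by chromatography; F2 is returned to the mixture by base-catalysed retro-aldol/aldol equilibration (catalytic KOt-Bu, THF, −40 °C) and recycled. F1 then undergoes the standard Evans–Tishchenko reduction with 25 and catalytic SmI2 (0.3 equiv, THF, −10 °C), which rejoins the route at 29.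

2. Step 7. Addition to a carbonyl shielded on one face by the ethynyl group and on the other by the silyloxy group may be too slow, and the basic phosphonate anion may instead open the β,γ-unsaturated cyclobutanone. The fallback sets out from 11 and replaces olefination by addition and elimination. Lithiated propanenitrile (propanenitrile, LDA, THF, −78 °C), a smaller and more reactive nucleophile, adds at a temperature where the cyclobutoxide should not fragment, giving the tertiary cyclobutanol 2-[2-{[tert-butyl(dimethyl)silyl]oxy}-7-ethynyl-6-hydroxy-7-methyl-4-methylidenebicyclo[3.1.1]heptan-6-yl]propanenitrile F3. Syn-elimination with methyl N-(triethylammoniosulfonyl)carbamate (Burgess reagent, benzene, 50 °C) can only take the hydrogen at the nitrile carbon, since the other β-hydrogens are at bridgeheads, and rejoins the route at 12.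

3. Step 14. Water attack on the gold-bound alkyne next to the quaternary C2 and under the gem-dimethyl arm may be slow, or the neighbouring aldehyde oxygen may capture the activated alkyne and divert it to cyclic enol ethers. The fallback sets out from 20 and reverses the order of hydration and bromination. Hg(OTf)2 (5 mol %), H2O, MeCN, rt should hydrate the terminal alkyne (Markovnikov) to the methyl ketone 2-[(1R,5R,6R,7S)-6-acetyl-4,6-dimethyl-2-oxobicyclo[3.1.1]hept-3-en-7-yl]-2-methylpropanal F4. Phenyltrimethylammonium tribromide (1.0 equiv, THF, 0 °C) then brominates the only enolisable methyl ketone position and rejoins the route at 22.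

Further compounds
F1 | step 17 | (1R,2R,5R,7S,8R)-5-hydroxy-2,6,6,11-tetramethyltricyclo[5.4.0.0^2,8]undec-10-ene-3,9-dione | O=C1C[C@@H](O)C(C)(C)[C@@H]2[C@H]3C(=O)C=C(C)[C@@H]2[C@]31C
F2 | step 17 | (1R,2R,5S,7S,8R)-5-hydroxy-2,6,6,11-tetramethyltricyclo[5.4.0.0^2,8]undec-10-ene-3,9-dione | O=C1C[C@H](O)C(C)(C)[C@@H]2[C@H]3C(=O)C=C(C)[C@@H]2[C@]31C
F3 | step 7 | 2-[2-{[tert-butyl(dimethyl)silyl]oxy}-7-ethynyl-6-hydroxy-7-methyl-4-methylidenebicyclo[3.1.1]heptan-6-yl]propanenitrile (ring as in 11) | C#C[C@@]1(C)[C@H]2C(O)(C(C)C#N)[C@@H]1C(=C)C[C@@H]2O[Si](C)(C)C(C)(C)C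
F4 | step 14 | 2-[(1R,5R,6R,7S)-6-acetyl-4,6-dimethyl-2-oxobicyclo[3.1.1]hept-3-en-7-yl]-2-methylpropanal | CC(=O)[C@@]1(C)[C@H]2[C@@H](C(C)(C)C=O)[C@@H]1C(C)=CC2=O
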